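**Plan**

1. Numbering (squalene-type chain): C2(Me2)–C3(OH)–C4–C5–C6(Me)–C7(O)–C8–C9–C10(=CH2)–C11–C12–C13–C14–C15(Me,OAc)–C16–C17–C18(O)–C19(Me)–C20–C21–C22(=O)–C23(Me2); ring A = left oxepane (O, C2–C7), ring B = left cyclohexane (C6–C11), ring C = right cyclohexane (C14–C19), ring D = right oxepanone (C18–C23, O).
2. Cuts, in retrosynthetic order: C6–C11 and O–C2 (rings B and A, one cascade on a 2,3:6,7-diepoxide with a C10=C11 allylsilane); the C15 O-acetyl and C22=O; C12–C13 (sulfone alkylation); C15–CH3 (methyl addition to a C15 ketone); C14–C19 and O–C23 (rings C and D, the same cascade).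
3. Both halves are cut back to one diepoxy allylsilane building block (six steps from geranyl bromide and methyl acetoacetate), which the hidden twofold symmetry of the carbon skeleton allows.
4. Forward order: rings D and C (step 8), the C15 carbinol (steps 9–10), the C12–C13 union with a second molecule of the building block (steps 11–12), the C22 ketone and C15 acetate (steps 13–14), then ring A and, as the last ring, ring B (step 15).
5. Feature that makes the last event possible: the ether oxygen of ring A links C2 and C7, C7 is bonded to the methyl-bearing quaternary C6, and C6 is bonded to C11 next to the exocyclic C10=CH2 of ring B. This is the imprint of an epoxonium ion (O on C2, C6 and C7) opened at C6 by a C10=C11 allylsilane.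
6. Stereochemistry: C3, C7 and C18 (and C22 before oxidation) come from Shi epoxidation with the L-fructose-derived ketone; C6 and C19 from anti opening of the trans-epoxides; C11 and C14 from chair transition states of the Z-allylsilanes; C15 from equatorial methyl addition.

Key step: step 15

Remark (assumption): the target is taken to be exactly the given SMILES, i.e. (3S,6S,7S,11R,14S,15R,18S,19S) in the numbering above, and the L-fructose-derived enantiomer of the Shi ketone is taken as a purchasable catalyst. Names of the acyclic compounds use their own chain locants; C-numbers in the Why lines use the chain numbering of the plan.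

**Route**

Step 1
Reactants: 1 methyl acetoacetate; 2 geranyl bromide [(2E)-1-bromo-3,7-dimethylocta-2,6-diene]
Product: 3 methyl (6E)-7,11-dimethyl-3-oxododeca-6,10-dienoate
Conditions: NaH, THF, 0 °C; n-BuLi, 0 °C; then 2, 0 °C to rt; 1 M HCl
Reagents that add atoms: none
Why: The acetoacetate dianion is alkylated only at its terminal, more nucleophilic carbon by the allylic bromide (dianion γ-alkylation, SN2), which gives the β-keto ester that later fixes the allylsilane geometry; no stereocentre is formed and the E-alkene of 2 is carried over.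

Step 2
Reactants: 3 methyl (6E)-7,11-dimethyl-3-oxododeca-6,10-dienoate
Product: 4 methyl (2Z,6E)-7,11-dimethyl-3-{[(trifluoromethyl)sulfonyl]oxy}dodeca-2,6,10-trienoate
Conditions: Tf2O, sat. aq. LiOH, hexanes, 5 °C
Reagents that add atoms: trifluoromethanesulfonic anhydride, O=S(=O)(OS(=O)(=O)C(F)(F)F)C(F)(F)F
Why: O-Sulfonylation of the lithium-chelated Z-enolate of the β-keto ester under biphasic (Schotten–Baumann-type) conditions should give the enol triflate with the triflyloxy group cis to the ester, which defines the geometry of the later allylsilane double bond.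

Step 3
Reactants: 4 methyl (2Z,6E)-7,11-dimethyl-3-{[(trifluoromethyl)sulfonyl]oxy}dodeca-2,6,10-trienoate
Product: 5 methyl (2Z,6E)-7,11-dimethyl-3-[(trimethylsilyl)methyl]dodeca-2,6,10-trienoate
Conditions: Me3SiCH2MgCl, Pd(PPh3)4 (5 mol %), THF, 0 °C to rt
Reagents that add atoms: (trimethylsilyl)methylmagnesium chloride, C[Si](C)(C)C[Mg]Cl
Why: Kumada cross-coupling on zerovalent palladium (oxidative addition, transmetalation, reductive elimination) replaces the triflate with retention of alkene geometry, so the CH2SiMe3 group ends up cis to the ester carbon (2Z), and the ester is not attacked at this temperature.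

Step 4
Reactants: 5 methyl (2Z,6E)-7,11-dimethyl-3-[(trimethylsilyl)methyl]dodeca-2,6,10-trienoate
Product: 6 methyl (2Z,6S,7S,10S)-6,7:10,11-diepoxy-7,11-dimethyl-3-[(trimethylsilyl)methyl]dodec-2-enoate
Conditions: L-fructose-derived Shi ketone (0.6 equiv), Oxone (2KHSO5·KHSO4·K2SO4), K2CO3, Bu4NHSO4, MeCN–CH2(OMe)2, aq. Na2B4O7 buffer, 0 °C
Reagents that add atoms: potassium peroxymonosulfate (the oxidant of Oxone), [K+].[O-]S(=O)(=O)OO
Why: Shi asymmetric epoxidation, in which the chiral dioxirane formed from the ketone and KHSO5 transfers oxygen through a spiro transition state to one face of each electron-rich trisubstituted alkene, should set the 6S,7S and 10S epoxides, while the ester-conjugated double bond is too electron-poor to react.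

Step 5
Reactants: 6 methyl (2Z,6S,7S,10S)-6,7:10,11-diepoxy-7,11-dimethyl-3-[(trimethylsilyl)methyl]dodec-2-enoate
Product: 7 (2Z,6S,7S,10S)-6,7:10,11-diepoxy-7,11-dimethyl-3-[(trimethylsilyl)methyl]dodec-2-en-1-ol
Conditions: i-Bu2AlH (2.2 equiv), CH2Cl2, −78 °C; aq. potassium sodium tartrate (KNaC4H4O6)
Reagents that add atoms: none
Why: 1,2-Reduction of the conjugated ester by the aluminium hydride at low temperature gives the allylic alcohol, and the trisubstituted epoxides and the allylsilane are not touched under these conditions.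

Step 6
Reactants: 7 (2Z,6S,7S,10S)-6,7:10,11-diepoxy-7,11-dimethyl-3-[(trimethylsilyl)methyl]dodec-2-en-1-ol
Product: 9 (2Z,6S,7S,10S)-1-bromo-6,7:10,11-diepoxy-7,11-dimethyl-3-[(trimethylsilyl)methyl]dodec-2-ene, via allylic mesylate 8 (not isolated)
Conditions: MsCl, Et3N, THF, −40 °C; then LiBr, 0 °C
Reagents that add atoms: lithium bromide, [Li+].[Br-]; methanesulfonyl chloride, CS(=O)(=O)Cl (its atoms are found only in intermediate 8)
Why: Sulfonylation of the primary allylic alcohol and SN2 displacement by bromide in the same flask avoid acid, so the epoxides stay closed and the double bond keeps its position and geometry.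

Step 7
Reactants: 9 (2Z,6S,7S,10S)-1-bromo-6,7:10,11-diepoxy-7,11-dimethyl-3-[(trimethylsilyl)methyl]dodec-2-ene
Product: 10 (2Z,6S,7S,10S)-6,7:10,11-diepoxy-7,11-dimethyl-1-(phenylsulfonyl)-3-[(trimethylsilyl)methyl]dodec-2-ene
Conditions: PhSO2Na, DMF, rt
Reagents that add atoms: sodium benzenesulfinate, [Na+].[O-]S(=O)c1ccccc1
Why: S-Alkylation of the sulfinate anion by the primary allylic bromide (SN2) installs the sulfone that later stabilizes the C13 carbanion.

Step 8
Reactants: 10 (2Z,6S,7S,10S)-6,7:10,11-diepoxy-7,11-dimethyl-1-(phenylsulfonyl)-3-[(trimethylsilyl)methyl]dodec-2-ene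
Product: 12 (3S,5aS,6R,9aS)-2,2,5a-trimethyl-7-methylidene-6-[(phenylsulfonyl)methyl]decahydro-1-benzoxepin-3-ol, via silyl ether 11 (not isolated)
Conditions: Me3SiOTf (1.1 equiv), 2,6-di-tert-butyl-4-methylpyridine, CH2Cl2, −78 °C; then 1 M HCl, THF, 0 °C
Reagents that add atoms: trimethylsilyl trifluoromethanesulfonate, C[Si](C)(C)OS(=O)(=O)C(F)(F)F (its silyl group is found only in intermediate 11)
Why: In this silyl triflate-promoted tandem oxa-/carbacyclization of the 1,5-diepoxide, the silylated terminal epoxide is opened at its tertiary carbon C23 by the oxygen of the internal epoxide and the resulting epoxonium ion is opened anti at its tertiary carbon C19 by the allylsilane through a chair transition state, which should give the trans-fused rings D and C with the C13 arm equatorial (H-14 axial, trans to the C19 methyl) and, after loss of the silyl group, only the exocyclic alkene, before dilute acid cleaves the C22 silyl ether.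

Step 9
Reactants: 12 (3S,5aS,6R,9aS)-2,2,5a-trimethyl-7-methylidene-6-[(phenylsulfonyl)methyl]decahydro-1-benzoxepin-3-ol
Product: 14 (3S,5aS,6S,9aS)-3-hydroxy-2,2,5a-trimethyl-6-[(phenylsulfonyl)methyl]octahydro-1-benzoxepin-7(2H)-one, via secondary ozonide 13 (not isolated)
Conditions: O3, CH2Cl2, −78 °C; then PPh3, −78 °C to rt
Reagents that add atoms: ozone, [O-][O+]=O
Why: Ozonolysis of the only alkene, the exocyclic 1,1-disubstituted one, with reductive work-up gives the C15 ketone, and the equatorial C14 substituent is the thermodynamically favoured epimer, so it is not at risk.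

Step 10
Reactants: 14 (3S,5aS,6S,9aS)-3-hydroxy-2,2,5a-trimethyl-6-[(phenylsulfonyl)methyl]octahydro-1-benzoxepin-7(2H)-one
Product: 15 (3S,5aS,6S,7R,9aS)-2,2,5a,7-tetramethyl-6-[(phenylsulfonyl)methyl]decahydro-1-benzoxepine-3,7-diol
Conditions: MeMgBr (3 equiv), CeCl3, THF, −78 °C; then H2O
Reagents that add atoms: methylmagnesium bromide, C[Mg]Br
Why: The weakly basic organocerium reagent formed from MeMgBr and CeCl3 adds to the ketone in preference to enolizing it (1,2-addition) and approaches along the equatorial trajectory because the axial face is blocked by the syn-axial C19 methyl group, so the new methyl group becomes equatorial and the C15 hydroxyl axial (15R).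

Step 11
Reactants: 15 (3S,5aS,6S,7R,9aS)-2,2,5a,7-tetramethyl-6-[(phenylsulfonyl)methyl]decahydro-1-benzoxepine-3,7-diol; 9 (2Z,6S,7S,10S)-1-bromo-6,7:10,11-diepoxy-7,11-dimethyl-3-[(trimethylsilyl)methyl]dodec-2-ene
Product: 16 (3S,5aS,6S,7R,9aS)-6-[(3Z,7S,8S,11S)-7,8:11,12-diepoxy-8,12-dimethyl-1-(phenylsulfonyl)-4-[(trimethylsilyl)methyl]tridec-3-en-1-yl]-2,2,5a,7-tetramethyldecahydro-1-benzoxepine-3,7-diol (both epimers at the sulfone carbon)
Conditions: 15, n-BuLi (3.1 equiv), THF–HMPA, −78 to −40 °C; then 9, −78 °C; then H2O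
Reagents that add atoms: none
Why: The α-sulfonyl carbanion, generated beside the two lithium alkoxides, is alkylated by the primary allylic bromide in an SN2 reaction that forms the C12–C13 bond, and the new stereocentre at the sulfone carbon is of no consequence because the sulfonyl group is removed in step 12.

Step 12
Reactants: 16 the coupled sulfone named in step 11
Product: 17 (3S,5aS,6S,7R,9aS)-6-[(3Z,7S,8S,11S)-7,8:11,12-diepoxy-8,12-dimethyl-4-[(trimethylsilyl)methyl]tridec-3-en-1-yl]-2,2,5a,7-tetramethyldecahydro-1-benzoxepine-3,7-diol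
Conditions: 6% Na(Hg), Na2HPO4, MeOH–THF, −20 °C
Reagents that add atoms: none
Why: Reductive desulfonylation by electron transfer from the amalgam in buffered methanol replaces the sulfonyl group by hydrogen, and the epoxides, the allylsilane and the alcohols are inert to it.

Step 13
Reactants: 17 the diol named in step 12
Product: 18 (5aS,6S,7R,9aS)-6-[(3Z,7S,8S,11S)-7,8:11,12-diepoxy-8,12-dimethyl-4-[(trimethylsilyl)methyl]tridec-3-en-1-yl]-7-hydroxy-2,2,5a,7-tetramethyloctahydro-1-benzoxepin-3(2H)-one
Conditions: Dess–Martin periodinane, NaHCO3, CH2Cl2, 0 °C to rt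
Reagents that add atoms: none
Why: Dess–Martin oxidation converts the only secondary alcohol into the C22 ketone under buffered conditions, and the tertiary C15 alcohol cannot be oxidized.

Step 14
Reactants: 18 the hydroxy ketone named in step 13
Product: 19 (5aS,6S,7R,9aS)-6-[(3Z,7S,8S,11S)-7,8:11,12-diepoxy-8,12-dimethyl-4-[(trimethylsilyl)methyl]tridec-3-en-1-yl]-2,2,5a,7-tetramethyl-3-oxodecahydro-1-benzoxepin-7-yl acetate
Conditions: Ac2O, Et3N, DMAP, CH2Cl2, rt to 40 °C
Reagents that add atoms: acetic anhydride, CC(=O)OC(C)=O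
Why: Nucleophilic catalysis by DMAP (through the N-acetylpyridinium ion) acylates the remaining tertiary alcohol under basic conditions that the epoxides, the allylsilane and the ketone tolerate.

Step 15
Reactants: 19 the diepoxy allylsilane keto acetate named in step 14
Product: 21 target CNP0148623.1, (5aS,6S,7R,9aS)-6-{2-[(3S,5aS,6R,9aS)-3-hydroxy-2,2,5a-trimethyl-7-methylidenedecahydro-1-benzoxepin-6-yl]ethyl}-2,2,5a,7-tetramethyl-3-oxodecahydro-1-benzoxepin-7-yl acetate, via silyl ether 20 (not isolated)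
Conditions: Me3SiOTf (1.1 equiv), 2,6-di-tert-butyl-4-methylpyridine, CH2Cl2, −78 °C; then 1 M HCl, THF, 0 °C
Reagents that add atoms: trimethylsilyl trifluoromethanesulfonate, C[Si](C)(C)OS(=O)(=O)C(F)(F)F (its silyl group is found only in intermediate 20)
Why: Me3SiOTf silylates the terminal 2,3-epoxide, the oxygen of the 6,7-epoxide opens it at the tertiary carbon C2 to give a bicyclic epoxonium ion (this closes ring A in the 7-endo mode, the ether oxygen ending on C2 and C7), and the C10=C11 allylsilane then opens the epoxonium ion at its tertiary carbon C6 anti to the breaking C6–O bond, closing ring B by C6–C11 bond formation (6-endo at the alkene), after which the β-silyl cation at C10 loses its silyl group to give only the exocyclic C10=CH2 and to regenerate Me3SiOTf. The closest known reaction type is the silyl triflate-promoted tandem oxa-/carbacyclization of 1,5-diepoxides that end in a π-nucleophile, combined with epoxide-initiated, allylsilane-terminated cation–olefin cyclization. C3 and C7 keep the configuration set by the Shi epoxidation because their C–O bonds are never broken, and C6 is formed by stereospecific inversion of the trans-epoxide, which places its methyl group axial and trans to H-7. C11 is set by the chair transition state of the Z-allylsilane, which puts the C12 chain equatorial and H-11 axial, cis to H-7 and trans to the C6 methyl group. The step needs opening of both epoxides at their tertiary carbons, terminal before internal, which the trisubstituted pattern (charge at C2 and C6) and the better accessibility of the terminal epoxide should secure, and it needs the ketone and the tertiary acetate of rings D and C to stay untouched, which the low temperature and the hindered pyridine base should secure. Dilute acid in the work-up cleaves the C3 silyl ether 20 to give 21.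

**Compound list**

1 | methyl acetoacetate (methyl 3-oxobutanoate) | CC(=O)CC(=O)OC | starting material
2 | geranyl bromide, (2E)-1-bromo-3,7-dimethylocta-2,6-diene | CC(C)=CCC/C(C)=C/CBr | starting material
3 | methyl (6E)-7,11-dimethyl-3-oxododeca-6,10-dienoate | COC(=O)CC(=O)CC/C=C(\C)CCC=C(C)C | intermediate
4 | methyl (2Z,6E)-7,11-dimethyl-3-{[(trifluoromethyl)sulfonyl]oxy}dodeca-2,6,10-trienoate | COC(=O)/C=C(\OS(=O)(=O)C(F)(F)F)CC/C=C(\C)CCC=C(C)C | intermediate
5 | methyl (2Z,6E)-7,11-dimethyl-3-[(trimethylsilyl)methyl]dodeca-2,6,10-trienoate | COC(=O)/C=C(\C[Si](C)(C)C)CC/C=C(\C)CCC=C(C)C | intermediate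
6 | methyl (2Z,6S,7S,10S)-6,7:10,11-diepoxy-7,11-dimethyl-3-[(trimethylsilyl)methyl]dodec-2-enoate | COC(=O)/C=C(\C[Si](C)(C)C)CC[C@@H]1O[C@@]1(C)CC[C@@H]1OC1(C)C | intermediate
7 | (2Z,6S,7S,10S)-6,7:10,11-diepoxy-7,11-dimethyl-3-[(trimethylsilyl)methyl]dodec-2-en-1-ol | OC/C=C(\C[Si](C)(C)C)CC[C@@H]1O[C@@]1(C)CC[C@@H]1OC1(C)C | intermediate
8 | methanesulfonate of 7 (allylic mesylate, not isolated) | CS(=O)(=O)OC/C=C(\C[Si](C)(C)C)CC[C@@H]1O[C@@]1(C)CC[C@@H]1OC1(C)C | intermediate
9 | (2Z,6S,7S,10S)-1-bromo-6,7:10,11-diepoxy-7,11-dimethyl-3-[(trimethylsilyl)methyl]dodec-2-ene | BrC/C=C(\C[Si](C)(C)C)CC[C@@H]1O[C@@]1(C)CC[C@@H]1OC1(C)C | intermediate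
10 | (2Z,6S,7S,10S)-6,7:10,11-diepoxy-7,11-dimethyl-1-(phenylsulfonyl)-3-[(trimethylsilyl)methyl]dodec-2-ene | O=S(=O)(C/C=C(\C[Si](C)(C)C)CC[C@@H]1O[C@@]1(C)CC[C@@H]1OC1(C)C)c1ccccc1 | intermediate
11 | 3-O-trimethylsilyl ether of 12 (not isolated) | O=S(=O)(C[C@H]1[C@]2(C)CC[C@H](O[Si](C)(C)C)C(C)(C)O[C@H]2CCC1=C)c1ccccc1 | intermediate
12 | (3S,5aS,6R,9aS)-2,2,5a-trimethyl-7-methylidene-6-[(phenylsulfonyl)methyl]decahydro-1-benzoxepin-3-ol (trans-fused rings D/C) | O=S(=O)(C[C@H]1[C@]2(C)CC[C@H](O)C(C)(C)O[C@H]2CCC1=C)c1ccccc1 | intermediate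
13 | secondary ozonide of 12 (spiro-1,2,4-trioxolane at C15, either configuration at the spiro carbon, not isolated) | O=S(=O)(C[C@H]1[C@]2(C)CC[C@H](O)C(C)(C)O[C@H]2CCC13OOCO3)c1ccccc1 | intermediate
14 | (3S,5aS,6S,9aS)-3-hydroxy-2,2,5a-trimethyl-6-[(phenylsulfonyl)methyl]octahydro-1-benzoxepin-7(2H)-one | O=S(=O)(C[C@H]1[C@]2(C)CC[C@H](O)C(C)(C)O[C@H]2CCC1=O)c1ccccc1 | intermediate
15 | (3S,5aS,6S,7R,9aS)-2,2,5a,7-tetramethyl-6-[(phenylsulfonyl)methyl]decahydro-1-benzoxepine-3,7-diol | O=S(=O)(C[C@H]1[C@]2(C)CC[C@H](O)C(C)(C)O[C@H]2CC[C@@]1(C)O)c1ccccc1 | intermediate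
16 | (3S,5aS,6S,7R,9aS)-6-[(3Z,7S,8S,11S)-7,8:11,12-diepoxy-8,12-dimethyl-1-(phenylsulfonyl)-4-[(trimethylsilyl)methyl]tridec-3-en-1-yl]-2,2,5a,7-tetramethyldecahydro-1-benzoxepine-3,7-diol (both epimers at the sulfone carbon) | O=S(=O)(C(C/C=C(\C[Si](C)(C)C)CC[C@@H]3O[C@@]3(C)CC[C@@H]3OC3(C)C)[C@H]1[C@]2(C)CC[C@H](O)C(C)(C)O[C@H]2CC[C@@]1(C)O)c1ccccc1 | intermediate
17 | (3S,5aS,6S,7R,9aS)-6-[(3Z,7S,8S,11S)-7,8:11,12-diepoxy-8,12-dimethyl-4-[(trimethylsilyl)methyl]tridec-3-en-1-yl]-2,2,5a,7-tetramethyldecahydro-1-benzoxepine-3,7-diol | C(C/C=C(\C[Si](C)(C)C)CC[C@@H]3O[C@@]3(C)CC[C@@H]3OC3(C)C)[C@H]1[C@]2(C)CC[C@H](O)C(C)(C)O[C@H]2CC[C@@]1(C)O | intermediate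
18 | (5aS,6S,7R,9aS)-6-[(3Z,7S,8S,11S)-7,8:11,12-diepoxy-8,12-dimethyl-4-[(trimethylsilyl)methyl]tridec-3-en-1-yl]-7-hydroxy-2,2,5a,7-tetramethyloctahydro-1-benzoxepin-3(2H)-one | C(C/C=C(\C[Si](C)(C)C)CC[C@@H]3O[C@@]3(C)CC[C@@H]3OC3(C)C)[C@H]1[C@]2(C)CCC(=O)C(C)(C)O[C@H]2CC[C@@]1(C)O | intermediate
19 | (5aS,6S,7R,9aS)-6-[(3Z,7S,8S,11S)-7,8:11,12-diepoxy-8,12-dimethyl-4-[(trimethylsilyl)methyl]tridec-3-en-1-yl]-2,2,5a,7-tetramethyl-3-oxodecahydro-1-benzoxepin-7-yl acetate | C(C/C=C(\C[Si](C)(C)C)CC[C@@H]3O[C@@]3(C)CC[C@@H]3OC3(C)C)[C@H]1[C@]2(C)CCC(=O)C(C)(C)O[C@H]2CC[C@@]1(C)OC(C)=O | intermediate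
20 | 3-O-trimethylsilyl ether of 21 (not isolated) | C=C1CC[C@@H]2OC(C)(C)[C@@H](O[Si](C)(C)C)CC[C@@]2(C)[C@@H]1CC[C@H]1[C@]2(C)CCC(=O)C(C)(C)O[C@H]2CC[C@@]1(C)OC(C)=O | intermediate
21 | CNP0148623.1, (5aS,6S,7R,9aS)-6-{2-[(3S,5aS,6R,9aS)-3-hydroxy-2,2,5a-trimethyl-7-methylidenedecahydro-1-benzoxepin-6-yl]ethyl}-2,2,5a,7-tetramethyl-3-oxodecahydro-1-benzoxepin-7-yl acetate | C=C1CC[C@@H]2OC(C)(C)[C@@H](O)CC[C@@]2(C)[C@@H]1CC[C@H]1[C@]2(C)CCC(=O)C(C)(C)O[C@H]2CC[C@@]1(C)OC(C)=O | target

**Step count and risks**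

Total step count: 15 steps. Longest linear sequence: 15 steps (from 1 and 2 to 21; bromide 9 re-enters the same line at step 11).

Steps most likely to fail:

1. Step 15. The silyl triflate may engage the right-half carbonyl groups instead of the terminal epoxide (ionisation or neighbouring-group participation of the tertiary acetate, silyl enol ether formation at the ring D ketone), and the epoxonium ion may be diverted before ring B closes. The fallback sets out from 18 and comes back at 21. The hydroxy ketone 18, which carries no acetate, would be submitted to the same diepoxide–allylsilane cascade with t-BuMe2SiOTf and 2,6-di-tert-butyl-4-methylpyridine (CH2Cl2, −78 °C), so that the C3 oxygen emerges as a robust silyl ether in the tetracyclic 3-O-tert-butyldimethylsilyl 15-alcohol F1. With the epoxides and the allylsilane consumed, the tertiary alcohol can be acetylated under forcing conditions (AcCl, PhNMe2, CHCl3, 50 °C) to give the silyl ether acetate F2, and Bu4NF in THF would remove the silyl group to give 21.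

2. Step 10. β-Elimination of benzenesulfinate from the β-sulfonyl ketone through its C14 enolate (retro-Michael) may compete with carbonyl addition. The fallback sets out from 14 and comes back at 15. The elimination is driven to completion on purpose (DBU, CH2Cl2, 0 °C) to give the exocyclic enone F3. Conjugate addition of PhSH (cat. Et3N, CH2Cl2), with equilibration of C14 to the equatorial isomer, gives the β-phenylthio ketone F4, in which thiolate is a much poorer leaving group. MeMgBr–CeCl3 then adds as in step 10 to give the sulfide diol F5, and mCPBA (2.2 equiv, NaHCO3, CH2Cl2, 0 °C) oxidizes the sulfide to sulfone 15. This detour also lowers the electron demand on sulfur only after the cascade of step 8, so step 8 is unchanged.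

3. Step 14. Acylation of the axial tertiary hydroxyl, which is flanked by the C14 side chain and syn-axial to the C19 methyl group, may be sluggish or incomplete under conditions mild enough for the epoxides and the allylsilane. The fallback sets out from 17 and comes back at 19. The secondary hydroxyl of 17 is silylated selectively (Et3SiCl, imidazole, CH2Cl2, 0 °C) to give the 22-O-triethylsilyl ether F6. The tertiary hydroxyl is then acylated as its potassium alkoxide (KN(SiMe3)2, THF, −78 °C; then Ac2O) to give the silyl ether acetate F7. Buffered fluoride (Bu4NF, AcOH, THF, 0 °C) frees the secondary alcohol to give the hydroxy acetate F8, and Dess–Martin oxidation as in step 13 gives 19.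

**Further compounds**

F1 | step 15 | 3-O-tert-butyldimethylsilyl ether of the 15-deacetyl target (tetracyclic 15-alcohol) | C=C1CC[C@@H]2OC(C)(C)[C@@H](O[Si](C)(C)C(C)(C)C)CC[C@@]2(C)[C@@H]1CC[C@H]1[C@]2(C)CCC(=O)C(C)(C)O[C@H]2CC[C@@]1(C)O
F2 | step 15 | 3-O-tert-butyldimethylsilyl ether of 21 | C=C1CC[C@@H]2OC(C)(C)[C@@H](O[Si](C)(C)C(C)(C)C)CC[C@@]2(C)[C@@H]1CC[C@H]1[C@]2(C)CCC(=O)C(C)(C)O[C@H]2CC[C@@]1(C)OC(C)=O
F3 | step 10 | (3S,5aS,9aS)-3-hydroxy-2,2,5a-trimethyl-6-methylideneoctahydro-1-benzoxepin-7(2H)-one | C=C1[C@]2(C)CC[C@H](O)C(C)(C)O[C@H]2CCC1=O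
F4 | step 10 | (3S,5aS,6S,9aS)-3-hydroxy-2,2,5a-trimethyl-6-[(phenylsulfanyl)methyl]octahydro-1-benzoxepin-7(2H)-one | c1ccccc1SC[C@H]1[C@]2(C)CC[C@H](O)C(C)(C)O[C@H]2CCC1=O
F5 | step 10 | (3S,5aS,6S,7R,9aS)-2,2,5a,7-tetramethyl-6-[(phenylsulfanyl)methyl]decahydro-1-benzoxepine-3,7-diol | c1ccccc1SC[C@H]1[C@]2(C)CC[C@H](O)C(C)(C)O[C@H]2CC[C@@]1(C)O
F6 | step 14 | 22-O-triethylsilyl ether of 17 | C(C/C=C(\C[Si](C)(C)C)CC[C@@H]3O[C@@]3(C)CC[C@@H]3OC3(C)C)[C@H]1[C@]2(C)CC[C@H](O[Si](CC)(CC)CC)C(C)(C)O[C@H]2CC[C@@]1(C)O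
F7 | step 14 | 15-O-acetate of the 22-O-triethylsilyl ether of 17 | C(C/C=C(\C[Si](C)(C)C)CC[C@@H]3O[C@@]3(C)CC[C@@H]3OC3(C)C)[C@H]1[C@]2(C)CC[C@H](O[Si](CC)(CC)CC)C(C)(C)O[C@H]2CC[C@@]1(C)OC(C)=O
F8 | step 14 | 15-O-acetate of 17 (free 22-alcohol) | C(C/C=C(\C[Si](C)(C)C)CC[C@@H]3O[C@@]3(C)CC[C@@H]3OC3(C)C)[C@H]1[C@]2(C)CC[C@H](O)C(C)(C)O[C@H]2CC[C@@]1(C)OC(C)=O
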